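The numbers of this flask were chosen freely; the run is a simulation.

**Small charge.** A small charge of free enzyme has to turn over a far larger charge of starting material, and it is lost to spent catalyst on the way.

starting material 0.10 M; second substrate 0.200 M; free enzyme 2.9 µM

    second substrate + loaded enzyme ⇌ second complex (K1 = 7.9 M⁻¹, k1 = 36000 M⁻¹ s⁻¹)
    first complex ⇌ loaded enzyme + first product (K2 = 0.927 M, k2 = 356 s⁻¹)
    second complex → free enzyme + target (k3 = 311 s⁻¹)
    second substrate + loaded enzyme → spent catalyst (k4 = 0.0982 M⁻¹ s⁻¹)
    starting material + free enzyme ⇌ first complex (K5 = 9.59 M⁻¹, k5 = 89500 M⁻¹ s⁻¹)

- apparent order in second substrate when 50 % of the starting material are converted (percent change of the rate of making target for one percent more second substrate charged)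

**Capture constant.** Second complex falls back at 4560 s⁻¹, much faster than it goes on to target at 311 s⁻¹. So I treated its formation as a pre-equilibrium and named one quantity: the capture constant κ, the second-order constant with which second substrate and loaded enzyme end in target, which is the forward rate constant of binding times the chance 6.39 % of going on. It comes to 2300 M⁻¹ s⁻¹.

**More second substrate.** At 50 % conversion I took starting material at 0.0500 M and second substrate, b, at 0.150 M. One turn of the catalyst then costs 6.02 ms in the two first-order steps, 2.90 ms for capture, and 6.08 ms for the like capture of starting material. Capture's share is 0.193. One percent more charged is 1.33 percent more b, so I reckoned an order of 0.258. Spent catalyst forms from the same pair, so in my reckoning each target costs k4/κ of catalyst at any b. That leaves 0.765 µM working, and this drops out of the order.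

**Faster binding.** One percent on the binding constants, forward and back together, raises κ by 6.39 % of that percent. This acts on capture time and more strongly on the catalyst saved, so I expected a sensitivity of 0.191.

**The forecast.** The forecast gave 0.29, from a share of 0.218 times 1.333, and held that the working catalyst stays the same whatever the charge, “so it cancels from the order”. It counted terms in first product that I did not, and my figure stands lower.

**The run.** The flask reached 50 % conversion at 6.96 min. Its order was 0.29, as forecast, and its sensitivity to the binding constants 0.19.

**Without return.** That order would change if second complex could not fall back: the reverse step carries part of it and part of the lost rate. For this flask without that step, κ becomes 36000 M⁻¹ s⁻¹, and by my reckoning 2.76 µM of catalyst stays working at 50 % conversion. I therefore reckoned a rate 4.41 times the actual one and an order of 0.0201. With the reverse step taken away, the run gave a rate 4.54 times the actual one, and the order fell from 0.29 to 0.023.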